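## Retrosynthetic overview

1. The C5–C1' bond is cut first: the target comes from a 5-bromo-dihydrobenzofuran core and O-(1-ethoxyethyl)-(R)-lactaldehyde. Chelation-controlled aryl addition sets C1' from the bought C2' centre, and the acetal falls off in the acidic quench.
2. The dihydrofuran ring is the only ring formed. It closes at O1–C2 by acid cyclisation of a 1-aryl-2-(2-hydroxyaryl)propan-1-ol, with C3 directing C2 to trans. That diol comes from a 2-arylpropanal and (3,4-dimethoxyphenyl)magnesium bromide.
3. The key C3–C3a bond and the C3 centre come from an aromatic Claisen ([3,3]) rearrangement of an (S,Z)-pent-3-en-2-yl aryl ether with 1,3-chirality transfer. The spent alkene is then cut to the aldehyde by ozonolysis.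
4. The ether comes from 4-bromo-2-methoxyphenol and methyl (R)-lactate (Mitsunobu inversion, then ester to Z-propenyl).
5. Both benzene rings are bought. Methyl (R)-lactate is the only source of chirality and is used twice.

Assumption: methyl (R)-lactate (methyl D-lactate) is taken as an inexpensive commercial chiral starting material; the 1-ethoxyethyl acetal carbon is carried as an epimer mixture and left undefined in the SMILES.

## Route

Step 1
Reactants: 1 4-bromo-2-methoxyphenol; 2 methyl (2R)-2-hydroxypropanoate (methyl (R)-lactate)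
Product: 3 methyl (2S)-2-(4-bromo-2-methoxyphenoxy)propanoate
Conditions: PPh3, DIAD, THF, 0 °C → rt
Reagents that add atoms: none
Why: Mitsunobu etherification of the phenol with the secondary lactate hydroxyl is an SN2 displacement with clean inversion, so the bought (R) centre becomes the (S)-aryloxy centre.

Step 2
Reactants: 3 methyl (2S)-2-(4-bromo-2-methoxyphenoxy)propanoate
Product: 5 4-bromo-2-methoxy-1-{[(2S,3Z)-pent-3-en-2-yl]oxy}benzene, via aryloxy aldehyde 4 (not isolated)
Conditions: i-Bu2AlH (1.1 equiv), CH2Cl2, −78 °C; then Ph3P=CHCH3 (from EtPPh3Br + KN(SiMe3)2, THF), −78 °C → rt; aq. KNaC4H4O6 work-up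
Reagents that add atoms: ethyltriphenylphosphonium bromide, CC[P+](c1ccccc1)(c1ccccc1)c1ccccc1.[Br-]
Why: Partial ester reduction stops at the aluminium hemiacetal, which releases aldehyde 4 into a salt-free Wittig olefination with the non-stabilised ylide (Z-selective), and trapping in the same flask keeps the epimerisable (S) centre intact.

Step 3
Reactants: 5 4-bromo-2-methoxy-1-{[(2S,3Z)-pent-3-en-2-yl]oxy}benzene
Product: 6 4-bromo-2-methoxy-6-[(2S,3E)-pent-3-en-2-yl]phenol
Conditions: PhNEt2 (degassed), 185 °C, sealed tube, ca. 12 h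
Reagents that add atoms: none
Why: Aromatic Claisen ([3,3]-sigmatropic) rearrangement to the only free ortho position runs through a chair transition state with the carbinol methyl equatorial (the other chair would put two methyls syn-axial), so the ether centre is transferred suprafacially to the new benzylic (S) centre and the new alkene is E.

Step 4
Reactants: 6 4-bromo-2-methoxy-6-[(2S,3E)-pent-3-en-2-yl]phenol
Product: 7 (2R)-2-(5-bromo-2-hydroxy-3-methoxyphenyl)propanal (present mainly as its lactol; used crude)
Conditions: O3, CH2Cl2, −78 °C (Sudan Red 7B end point); then PPh3, −78 °C → rt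
Reagents that add atoms: ozone, [O-][O+]=O
Why: Ozonolysis with reductive work-up cleaves the isolated alkene much faster than ozone attacks the arene; the benzylic centre is untouched (S becomes R only by priority change) and is shielded from enolisation because the aldehyde closes to a lactol.

Step 5
Reactants: 7 (2R)-2-(5-bromo-2-hydroxy-3-methoxyphenyl)propanal; 8 (3,4-dimethoxyphenyl)magnesium bromide
Product: 9 (1S,2R)-2-(5-bromo-2-hydroxy-3-methoxyphenyl)-1-(3,4-dimethoxyphenyl)propan-1-ol (expected major epimer; the C1 epimer is carried along)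
Conditions: 8 (3 equiv, THF), −78 → 0 °C; then H2O/NH4Cl
Reagents that add atoms: none
Why: In this Grignard addition the first equivalent opens the lactol as its magnesium phenoxide and the second adds to the aldehyde faster than it enolises it (Felkin–Anh sense expected), and the carbinol configuration does not matter because the next step is stereoconvergent.

Step 6
Reactants: 9 (1S,2R)-2-(5-bromo-2-hydroxy-3-methoxyphenyl)-1-(3,4-dimethoxyphenyl)propan-1-ol
Product: 10 (2R,3R)-5-bromo-2-(3,4-dimethoxyphenyl)-7-methoxy-3-methyl-2,3-dihydro-1-benzofuran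
Conditions: TsOH·H2O (10 mol %), CH2Cl2, 0 °C → rt
Reagents that add atoms: none
Why: Acid-catalysed cyclodehydration (SN1) forms the 3,4-dimethoxybenzylic cation, which the neighbouring phenol captures anti to the C3 methyl in a five-membered ring closure, so both carbinol epimers converge on the trans (2R,3R) ring.

Step 7
Reactants: 2 methyl (2R)-2-hydroxypropanoate
Product: 11 methyl (2R)-2-(1-ethoxyethoxy)propanoate
Conditions: ethyl vinyl ether, PPTS (cat.), CH2Cl2, 0 °C → rt
Reagents that add atoms: ethyl vinyl ether, C=COCC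
Why: Acid-catalysed addition of the alcohol to the enol ether (acetal protection) leaves the (R) centre untouched and gives a chelating, very acid-labile oxygen substituent.

Step 8
Reactants: 11 methyl (2R)-2-(1-ethoxyethoxy)propanoate
Product: 12 (2R)-2-(1-ethoxyethoxy)propanal
Conditions: i-Bu2AlH (1.05 equiv), CH2Cl2, −78 °C; aq. KNaC4H4O6 work-up; used fresh
Reagents that add atoms: none
Why: Partial reduction of the α-alkoxy ester stops at the chelated aluminium hemiacetal at −78 °C, giving the aldehyde without over-reduction or epimerisation.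

Step 9
Reactants: 10 (2R,3R)-5-bromo-2-(3,4-dimethoxyphenyl)-7-methoxy-3-methyl-2,3-dihydro-1-benzofuran; 12 (2R)-2-(1-ethoxyethoxy)propanal
Product: 16 (1R,2R)-1-[(2R,3R)-2-(3,4-dimethoxyphenyl)-7-methoxy-3-methyl-2,3-dihydro-1-benzofuran-5-yl]propane-1,2-diol (CNP0249073.1), via aryllithium 13 (not isolated), via arylmagnesium bromide 14 (not isolated), via ethoxyethyl-protected adduct 15 (not isolated)
Conditions: 10, t-BuLi (2.1 equiv), Et2O, −78 °C; MgBr2·OEt2 (2.5 equiv), −78 → −40 °C; 12 (1.5 equiv) in CH2Cl2, −78 °C; then 1 M aq. HCl, THF, 0 °C → rt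
Reagents that add atoms: none
Why: Bromine–lithium exchange and transmetalation give an aryl Grignard that adds to the MgBr2-chelated α-alkoxy aldehyde from the face opposite its methyl group (Cram chelate model), so the bought (R) centre sets C1' as R (threo), and the dilute-acid quench hydrolyses the acetal without ionising the β-oxygenated benzylic alcohol.

## Compound list

1 | 4-bromo-2-methoxyphenol | COc1cc(Br)ccc1O | starting material
2 | methyl (2R)-2-hydroxypropanoate (methyl (R)-lactate) | C[C@@H](O)C(=O)OC | starting material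
3 | methyl (2S)-2-(4-bromo-2-methoxyphenoxy)propanoate | C[C@H](Oc1ccc(Br)cc1OC)C(=O)OC | intermediate
4 | (2S)-2-(4-bromo-2-methoxyphenoxy)propanal (aryloxy aldehyde, not isolated) | C[C@H](Oc1ccc(Br)cc1OC)C=O | intermediate
5 | 4-bromo-2-methoxy-1-{[(2S,3Z)-pent-3-en-2-yl]oxy}benzene | C/C=C\[C@H](C)Oc1ccc(Br)cc1OC | intermediate
6 | 4-bromo-2-methoxy-6-[(2S,3E)-pent-3-en-2-yl]phenol | C/C=C/[C@H](C)c1cc(Br)cc(OC)c1O | intermediate
7 | (2R)-2-(5-bromo-2-hydroxy-3-methoxyphenyl)propanal (in equilibrium with its lactol) | O=C[C@H](C)c1cc(Br)cc(OC)c1O | intermediate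
8 | (3,4-dimethoxyphenyl)magnesium bromide | COc1ccc([Mg]Br)cc1OC | starting material
9 | (1S,2R)-2-(5-bromo-2-hydroxy-3-methoxyphenyl)-1-(3,4-dimethoxyphenyl)propan-1-ol | COc1ccc([C@@H](O)[C@H](C)c2cc(Br)cc(OC)c2O)cc1OC | intermediate
10 | (2R,3R)-5-bromo-2-(3,4-dimethoxyphenyl)-7-methoxy-3-methyl-2,3-dihydro-1-benzofuran | COc1ccc([C@@H]2Oc3c(OC)cc(Br)cc3[C@H]2C)cc1OC | intermediate
11 | methyl (2R)-2-(1-ethoxyethoxy)propanoate | C[C@@H](OC(C)OCC)C(=O)OC | intermediate
12 | (2R)-2-(1-ethoxyethoxy)propanal | C[C@@H](OC(C)OCC)C=O | intermediate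
13 | [(2R,3R)-2-(3,4-dimethoxyphenyl)-7-methoxy-3-methyl-2,3-dihydro-1-benzofuran-5-yl]lithium (aryllithium, not isolated) | COc1ccc([C@@H]2Oc3c(OC)cc([Li])cc3[C@H]2C)cc1OC | intermediate
14 | [(2R,3R)-2-(3,4-dimethoxyphenyl)-7-methoxy-3-methyl-2,3-dihydro-1-benzofuran-5-yl]magnesium bromide (not isolated) | COc1ccc([C@@H]2Oc3c(OC)cc([Mg]Br)cc3[C@H]2C)cc1OC | intermediate
15 | (1R,2R)-1-[(2R,3R)-2-(3,4-dimethoxyphenyl)-7-methoxy-3-methyl-2,3-dihydro-1-benzofuran-5-yl]-2-(1-ethoxyethoxy)propan-1-ol (not isolated) | COc1ccc([C@@H]2Oc3c(OC)cc([C@@H](O)[C@@H](C)OC(C)OCC)cc3[C@H]2C)cc1OC | intermediate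
16 | (1R,2R)-1-[(2R,3R)-2-(3,4-dimethoxyphenyl)-7-methoxy-3-methyl-2,3-dihydro-1-benzofuran-5-yl]propane-1,2-diol | COc1ccc([C@@H]2Oc3c(OC)cc([C@@H](O)[C@@H](C)O)cc3[C@H]2C)cc1OC | target

## Count and risks

Total step count: 9. Longest linear sequence: 7 (steps 1, 2, 3, 4, 5, 6, 9); steps 7 and 8 form the two-step side branch.

**Step 2.** The α-aryloxy aldehyde 4 may epimerise under the basic ylide, and any E-alkene would lead to the enantiomeric C3 after step 3. Both lower the ee of the core; 10 can be recrystallised to raise it. The fallback sets out from 12 (with 1) and comes back at 5. It builds the Z-alkene on the configurationally more robust O-alkyl aldehyde and makes the aryl ether last. Wittig reaction of 12 with Ph3P=CHCH3 gives (2R,3Z)-2-(1-ethoxyethoxy)pent-3-ene F1. Aqueous AcOH/THF then frees (2R,3Z)-pent-3-en-2-ol F2. Mitsunobu coupling of F2 with phenol 1 (PPh3, DIAD, inversion) gives 5.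

**Step 3.** The Z-ether rearranges slowly. At the temperature needed, the free phenol 6 can isomerise further (abnormal Claisen pathway to the 1-ethylallyl isomer), and chirality transfer may be incomplete. The fallback sets out from 5 and comes back at 6. It replaces the phenol-releasing rearrangement by an acylative one. Ether 5 is heated in PhNEt2 with acetic anhydride, so the phenol is captured as it forms as 4-bromo-2-methoxy-6-[(2S,3E)-pent-3-en-2-yl]phenyl acetate F3. F3 cannot enter the abnormal pathway. K2CO3 in MeOH at rt then returns 6.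

**Step 9.** Chelation control with an acetal-type oxygen and an aryl Grignard may be only moderate, giving erythro diol that must be separated, and the one-flask acid quench must not epimerise C1'. The fallback sets out from 10 (with 2) and comes back at 16. It sets C1' by hydride delivery instead of C–C bond formation.
- Ester 2 with MeNH(OMe)·HCl and i-PrMgCl gives (2R)-2-hydroxy-N-methoxy-N-methylpropanamide F4.
- TBSCl and imidazole convert F4 into (2R)-2-[(tert-butyldimethylsilyl)oxy]-N-methoxy-N-methylpropanamide F5.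
- Aryllithium 13 (from 10 and t-BuLi) acylates on F5 to give the α-silyloxy ketone F6.
- LiBH(s-Bu)3 in THF at −78 °C reduces the non-chelating ketone in the Felkin–Anh sense to the threo mono-silyl ether F7.
- Bu4NF gives 16.

## Further compounds

F1 | step 2 | (2R,3Z)-2-(1-ethoxyethoxy)pent-3-ene | C/C=C\[C@@H](C)OC(C)OCC
F2 | step 2 | (2R,3Z)-pent-3-en-2-ol | C/C=C\[C@@H](C)O
F3 | step 3 | 4-bromo-2-methoxy-6-[(2S,3E)-pent-3-en-2-yl]phenyl acetate | C/C=C/[C@H](C)c1cc(Br)cc(OC)c1OC(C)=O
F4 | step 9 | (2R)-2-hydroxy-N-methoxy-N-methylpropanamide | C[C@@H](O)C(=O)N(C)OC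
F5 | step 9 | (2R)-2-[(tert-butyldimethylsilyl)oxy]-N-methoxy-N-methylpropanamide | C[C@@H](O[Si](C)(C)C(C)(C)C)C(=O)N(C)OC
F6 | step 9 | (2R)-2-[(tert-butyldimethylsilyl)oxy]-1-[(2R,3R)-2-(3,4-dimethoxyphenyl)-7-methoxy-3-methyl-2,3-dihydro-1-benzofuran-5-yl]propan-1-one (α-silyloxy ketone) | COc1ccc([C@@H]2Oc3c(OC)cc(C(=O)[C@@H](C)O[Si](C)(C)C(C)(C)C)cc3[C@H]2C)cc1OC
F7 | step 9 | (1R,2R)-2-[(tert-butyldimethylsilyl)oxy]-1-[(2R,3R)-2-(3,4-dimethoxyphenyl)-7-methoxy-3-methyl-2,3-dihydro-1-benzofuran-5-yl]propan-1-ol (threo mono-silyl ether) | COc1ccc([C@@H]2Oc3c(OC)cc([C@@H](O)[C@@H](C)O[Si](C)(C)C(C)(C)C)cc3[C@H]2C)cc1OC
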